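**Retrosynthetic overview**
- Disydonol A is cut at the aryl benzyl ether: a phenoxide released by fluoride from silyl-protected (S)-sydonol attacks the benzylic bromide made from the same monomer, so both halves come from one intermediate.
- The tertiary carbinol of the monomer is cut at C2–C3 of the side chain: a configurationally stable (S)-α-carbamoyloxy benzyllithium (the carbinol carbon used as a nucleophile) is alkylated by 1-bromo-4-methylpentane with inversion, which sets the (S)-quaternary centre.
- The (S)-secondary carbamate comes from asymmetric transfer hydrogenation of silyl-protected methyl 4-acetyl-3-hydroxybenzoate, then carbamoylation and ester reduction.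
- No ring is formed; both benzene rings are bought with the starting ester.

Assumption: methyl 4-acetyl-3-hydroxybenzoate is taken as a catalogue starting material.

**Route**

Step 1
Reactants: 1 methyl 4-acetyl-3-hydroxybenzoate
Product: 2 methyl 4-acetyl-3-(triisopropylsilyloxy)benzoate
Conditions: TIPSCl, imidazole, DMF, rt
Reagents that add atoms: triisopropylsilyl chloride (TIPSCl), CC(C)[Si](Cl)(C(C)C)C(C)C
Why: Silyl ether formation on the phenol; the bulky, non-coordinating TIPS ether is inert to sBuLi and hydrides and neither directs lithiation nor chelates the later benzyllithium.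

Step 2
Reactants: 2 methyl 4-acetyl-3-(triisopropylsilyloxy)benzoate
Product: 3 methyl 4-[(1S)-1-hydroxyethyl]-3-(triisopropylsilyloxy)benzoate
Conditions: RuCl[(S,S)-TsDPEN](p-cymene) (1 mol %), HCO2H/Et3N (5:2), 30 °C
Reagents that add atoms: none
Why: Noyori asymmetric transfer hydrogenation of an aryl methyl ketone, in which the (S,S)-catalyst gives the (S)-carbinol as it does for acetophenone, leaving ester and silyl ether untouched.

Step 3
Reactants: 3 methyl 4-[(1S)-1-hydroxyethyl]-3-(triisopropylsilyloxy)benzoate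
Product: 4 methyl 4-[(1S)-1-(N,N-diisopropylcarbamoyloxy)ethyl]-3-(triisopropylsilyloxy)benzoate
Conditions: iPr2NCOCl, pyridine, 90 °C
Reagents that add atoms: N,N-diisopropylcarbamoyl chloride, CC(C)N(C(C)C)C(Cl)=O
Why: O-Carbamoylation at oxygen (the C–O bond of the stereocentre is not involved, so (S) is kept) installs the Hoppe carbamate that directs and stabilises the benzylic lithiation, and the alkoxide-free conditions avoid O-to-O silyl migration.

Step 4
Reactants: 4 methyl 4-[(1S)-1-(N,N-diisopropylcarbamoyloxy)ethyl]-3-(triisopropylsilyloxy)benzoate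
Product: 5 (1S)-1-[4-(hydroxymethyl)-2-(triisopropylsilyloxy)phenyl]ethyl N,N-diisopropylcarbamate
Conditions: LiBH4, THF, 0 °C → rt; then H2O
Reagents that add atoms: none
Why: Chemoselective borohydride reduction of the methyl ester to the benzylic alcohol (the hindered carbamate and the aryl silyl ether are inert to LiBH4) removes the only group that sBuLi would attack.

Step 5
Reactants: 5 (1S)-1-[4-(hydroxymethyl)-2-(triisopropylsilyloxy)phenyl]ethyl N,N-diisopropylcarbamate; 6 1-bromo-4-methylpentane
Product: 8 (2S)-2-[4-(hydroxymethyl)-2-(triisopropylsilyloxy)phenyl]-6-methylheptan-2-yl N,N-diisopropylcarbamate, via dilithiated carbamate 7 (not isolated)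
Conditions: sBuLi (2.3 equiv), TMEDA, Et2O, −78 °C, 1 h; 6 (3 equiv), −78 → −60 °C; then H2O
Reagents that add atoms: none
Why: Hoppe carbamate-directed benzylic lithiation (retention) gives a configurationally stable α-carbamoyloxy benzyllithium, a carbinol carbon of reversed polarity, and its anti-SE2 alkylation by the primary bromide (inversion at the carbanion, the course reported for alkyl halides with lithiated 1-arylethyl carbamates) joins two normally electrophilic carbons and turns the (S)-secondary into the (S)-tertiary carbamate while the hydroxymethyl group rides along as its lithium alkoxide.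

Step 6
Reactants: 8 (2S)-2-[4-(hydroxymethyl)-2-(triisopropylsilyloxy)phenyl]-6-methylheptan-2-yl N,N-diisopropylcarbamate
Product: 9 (2S)-2-[4-(hydroxymethyl)-2-(triisopropylsilyloxy)phenyl]-6-methylheptan-2-ol
Conditions: LiAlH4 (6 equiv), THF, 0 → 60 °C; then H2O
Reagents that add atoms: none
Why: Reductive carbamate cleavage by hydride attack at the carbonyl carbon (acyl–oxygen fission, so the quaternary C–O bond and its (S) configuration are untouched), with the shielded TIPS ether keeping the ortho oxygen from becoming a phenoxide next to a benzylic leaving group.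

Step 7 (run on about half of 9)
Reactants: 9 (2S)-2-[4-(hydroxymethyl)-2-(triisopropylsilyloxy)phenyl]-6-methylheptan-2-ol
Product: 10 (2S)-2-[4-(bromomethyl)-2-(triisopropylsilyloxy)phenyl]-6-methylheptan-2-ol
Conditions: CBr4, PPh3, CH2Cl2, 0 °C
Reagents that add atoms: carbon tetrabromide, BrC(Br)(Br)Br
Why: Appel bromination, in which only the unhindered primary benzylic alcohol forms the alkoxyphosphonium salt and is displaced by bromide while the tertiary alcohol next to the TIPS ether stays inert under these neutral conditions.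

Step 8
Reactants: 9 (2S)-2-[4-(hydroxymethyl)-2-(triisopropylsilyloxy)phenyl]-6-methylheptan-2-ol; 10 (2S)-2-[4-(bromomethyl)-2-(triisopropylsilyloxy)phenyl]-6-methylheptan-2-ol
Product: 13 disydonol A, via tetrabutylammonium phenoxide 11 (not isolated), via silyl ether 12 (not isolated)
Conditions: 9 (1.1 equiv), TBAF (1.05 equiv), THF, 0 °C; 10 (1.0 equiv), 0 °C → rt; then TBAF (1.5 equiv), rt; AcOH
Reagents that add atoms: none
Why: Fluoride-triggered Williamson ether synthesis, in which desilylation of 9 gives a naked phenoxide that is O-benzylated by 10 (far more nucleophilic than the alcohols, and with a free tertiary OH beside it there is no leaving group to eliminate), and a second charge of fluoride removes the last TIPS group without touching either stereocentre.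

**Compound list**
1 | methyl 4-acetyl-3-hydroxybenzoate | COC(=O)c1ccc(C(C)=O)c(O)c1 | starting material
2 | methyl 4-acetyl-3-(triisopropylsilyloxy)benzoate | COC(=O)c1ccc(C(C)=O)c(O[Si](C(C)C)(C(C)C)C(C)C)c1 | intermediate
3 | methyl 4-[(1S)-1-hydroxyethyl]-3-(triisopropylsilyloxy)benzoate | C[C@H](O)c1ccc(C(=O)OC)cc1O[Si](C(C)C)(C(C)C)C(C)C | intermediate
4 | methyl 4-[(1S)-1-(N,N-diisopropylcarbamoyloxy)ethyl]-3-(triisopropylsilyloxy)benzoate | C[C@H](OC(=O)N(C(C)C)C(C)C)c1ccc(C(=O)OC)cc1O[Si](C(C)C)(C(C)C)C(C)C | intermediate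
5 | (1S)-1-[4-(hydroxymethyl)-2-(triisopropylsilyloxy)phenyl]ethyl N,N-diisopropylcarbamate | C[C@H](OC(=O)N(C(C)C)C(C)C)c1ccc(CO)cc1O[Si](C(C)C)(C(C)C)C(C)C | intermediate
6 | 1-bromo-4-methylpentane | CC(C)CCCBr | starting material
7 | dilithio derivative of 5: (S)-configured α-lithiated carbamate (lithium in place of the benzylic hydrogen, retention) and lithium alkoxide at the CH2O group | C[C@]([Li])(OC(=O)N(C(C)C)C(C)C)c1ccc(CO[Li])cc1O[Si](C(C)C)(C(C)C)C(C)C | intermediate
8 | (2S)-2-[4-(hydroxymethyl)-2-(triisopropylsilyloxy)phenyl]-6-methylheptan-2-yl N,N-diisopropylcarbamate | CC(C)CCC[C@](C)(OC(=O)N(C(C)C)C(C)C)c1ccc(CO)cc1O[Si](C(C)C)(C(C)C)C(C)C | intermediate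
9 | (2S)-2-[4-(hydroxymethyl)-2-(triisopropylsilyloxy)phenyl]-6-methylheptan-2-ol | CC(C)CCC[C@](C)(O)c1ccc(CO)cc1O[Si](C(C)C)(C(C)C)C(C)C | intermediate
10 | (2S)-2-[4-(bromomethyl)-2-(triisopropylsilyloxy)phenyl]-6-methylheptan-2-ol | CC(C)CCC[C@](C)(O)c1ccc(CBr)cc1O[Si](C(C)C)(C(C)C)C(C)C | intermediate
11 | tetrabutylammonium 5-(hydroxymethyl)-2-[(2S)-2-hydroxy-6-methylheptan-2-yl]phenoxide | CC(C)CCC[C@](C)(O)c1ccc(CO)cc1[O-].CCCC[N+](CCCC)(CCCC)CCCC | intermediate
12 | (2S)-2-{4-[(5-(hydroxymethyl)-2-[(2S)-2-hydroxy-6-methylheptan-2-yl]phenoxy)methyl]-2-(triisopropylsilyloxy)phenyl}-6-methylheptan-2-ol (disydonol A carrying TIPS on its free phenol) | CC(C)CCC[C@](C)(O)c1ccc(COc2cc(CO)ccc2[C@@](C)(O)CCCC(C)C)cc1O[Si](C(C)C)(C(C)C)C(C)C | intermediate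
13 | disydonol A, 2-[(2S)-2-hydroxy-6-methylheptan-2-yl]-5-({5-(hydroxymethyl)-2-[(2S)-2-hydroxy-6-methylheptan-2-yl]phenoxy}methyl)phenol | CC(C)CCC[C@](C)(O)c1ccc(COc2cc(CO)ccc2[C@@](C)(O)CCCC(C)C)cc1O | target

**Step count and risks**

Total steps: 8. Longest linear sequence: 8 (1 → 2 → 3 → 4 → 5 → 8 → 9 → 10 → 13; compound 9 enters step 8 a second time as the nucleophile).

The three steps most likely to fail:

Step 5 (alkylation of the dianion). The SN2 attack of a hindered tertiary benzyllithium on an unactivated bromide must outrun racemisation and 1,2-carbamoyl shift, and the lithium alkoxide may make the dianion poorly soluble and sluggish. The fallback sets out from 5 and comes back at 8. The hydroxymethyl group of 5 is silylated (TBSCl, imidazole, DMF) to give (1S)-1-[4-({[tert-butyl(dimethyl)silyl]oxy}methyl)-2-(triisopropylsilyloxy)phenyl]ethyl N,N-diisopropylcarbamate F1. One equivalent of sBuLi/TMEDA in Et2O at −78 °C then gives the soluble monolithiated carbamate F2, which is alkylated with 6 to (2S)-2-[4-({[tert-butyl(dimethyl)silyl]oxy}methyl)-2-(triisopropylsilyloxy)phenyl]-6-methylheptan-2-yl N,N-diisopropylcarbamate F3. PPTS in MeOH removes only the primary TBS ether and returns 8.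

Step 6 (hydride cleavage of the hindered tertiary carbamate). The reduction may be slow. If the aryl silyl ether were lost first, the phenoxide next to the tertiary carbamate could expel it (o-quinone methide) and be reduced to the deoxy compound. The fallback sets out from 5 and comes back at 9, so it never forms a tertiary carbamate. It also replaces step 5 if the direct alkylation erodes the ee. 4-Methylpent-1-ene is hydroborated with BH3·SMe2 to tris(4-methylpentyl)borane F4. Compound 5 is lithiated to 7 as before and F4 is added at −78 °C. The borane attacks the benzylic carbon anti to lithium (inversion) to give the lithium borate complex F5. Its 1,2-alkyl shift, anti to the departing carbamate, gives the tertiary borane [(2R)-2-{4-[(lithiooxy)methyl]-2-(triisopropylsilyloxy)phenyl}-6-methylheptan-2-yl]bis(4-methylpentyl)borane F6 (the descriptor is R only because boron ranks lowest). NaOH/H2O2 at 0 °C oxidises C–B with retention and gives (S)-9 directly.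

Step 8 (one-pot fluoride coupling). Silyl exchange between the phenoxide and 10 would unmask the phenol of 10 and let it self-alkylate, and C-alkylation or residual fluoride could compete. The fallback sets out from 9 and comes back at 12, replacing the halide alkylation by a Mitsunobu coupling in which the nucleophile's own benzylic carbon is masked at the aldehyde level. Compound 9 is desilylated (TBAF, THF) to (S)-sydonol F7. MnO2 in CH2Cl2 oxidises only the benzylic alcohol and gives 3-hydroxy-4-[(2S)-2-hydroxy-6-methylheptan-2-yl]benzaldehyde F8. PPh3/DIAD in THF couples the phenol of F8 with the primary benzylic alcohol of a second portion of 9 to give 3-{[4-((2S)-2-hydroxy-6-methylheptan-2-yl)-3-(triisopropylsilyloxy)benzyl]oxy}-4-[(2S)-2-hydroxy-6-methylheptan-2-yl]benzaldehyde F9. NaBH4 in MeOH reduces the aldehyde to 12, which is desilylated with TBAF to 13 as in the last operation of step 8.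

**Further compounds**
F1 | step 5 | (1S)-1-[4-({[tert-butyl(dimethyl)silyl]oxy}methyl)-2-(triisopropylsilyloxy)phenyl]ethyl N,N-diisopropylcarbamate | C[C@H](OC(=O)N(C(C)C)C(C)C)c1ccc(CO[Si](C)(C)C(C)(C)C)cc1O[Si](C(C)C)(C(C)C)C(C)C
F2 | step 5 | (S)-configured α-lithiated derivative of F1 (monolithiated carbamate) | C[C@]([Li])(OC(=O)N(C(C)C)C(C)C)c1ccc(CO[Si](C)(C)C(C)(C)C)cc1O[Si](C(C)C)(C(C)C)C(C)C
F3 | step 5 | (2S)-2-[4-({[tert-butyl(dimethyl)silyl]oxy}methyl)-2-(triisopropylsilyloxy)phenyl]-6-methylheptan-2-yl N,N-diisopropylcarbamate | CC(C)CCC[C@](C)(OC(=O)N(C(C)C)C(C)C)c1ccc(CO[Si](C)(C)C(C)(C)C)cc1O[Si](C(C)C)(C(C)C)C(C)C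
F4 | step 6 | tris(4-methylpentyl)borane | CC(C)CCCB(CCCC(C)C)CCCC(C)C
F5 | step 6 | lithium borate complex from 7 and F4 (boron on the benzylic carbon, introduced with inversion) | C[C@@]([B-](CCCC(C)C)(CCCC(C)C)CCCC(C)C)(OC(=O)N(C(C)C)C(C)C)c1ccc(CO[Li])cc1O[Si](C(C)C)(C(C)C)C(C)C.[Li+]
F6 | step 6 | [(2R)-2-{4-[(lithiooxy)methyl]-2-(triisopropylsilyloxy)phenyl}-6-methylheptan-2-yl]bis(4-methylpentyl)borane | CC(C)CCC[C@](C)(B(CCCC(C)C)CCCC(C)C)c1ccc(CO[Li])cc1O[Si](C(C)C)(C(C)C)C(C)C
F7 | step 8 | (S)-sydonol, 5-(hydroxymethyl)-2-[(2S)-2-hydroxy-6-methylheptan-2-yl]phenol | CC(C)CCC[C@](C)(O)c1ccc(CO)cc1O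
F8 | step 8 | 3-hydroxy-4-[(2S)-2-hydroxy-6-methylheptan-2-yl]benzaldehyde | CC(C)CCC[C@](C)(O)c1ccc(C=O)cc1O
F9 | step 8 | 3-{[4-((2S)-2-hydroxy-6-methylheptan-2-yl)-3-(triisopropylsilyloxy)benzyl]oxy}-4-[(2S)-2-hydroxy-6-methylheptan-2-yl]benzaldehyde | CC(C)CCC[C@](C)(O)c1ccc(COc2cc(C=O)ccc2[C@@](C)(O)CCCC(C)C)cc1O[Si](C(C)C)(C(C)C)C(C)C
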